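**Retrosynthetic overview**
- The strategy rests on C3, the quaternary carbon that carries a methyl group, the vinyl group C1=C2, the E-alkene C4=C5 and the chain C15–C22; it is built as one corner of a cyclopropane C2–C3–C4 whose extra bond C2–C4 is cut later.
- Last bond: C7–C8, by copper-catalysed coupling of the chain tosylate 24 with the Grignard reagent of the methylenecyclohexane (ring C9–C14, from 4-methylcyclohexanone).
- C1=C2 and C4=C5 appear together when a carbanion at C1 opens the cyclopropane and expels the C5 oxygen of a 1,3-dioxane; C5 and C6 come from an Evans syn aldol on the cyclopropane aldehyde 13.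
- The cyclopropane and its fused γ-lactone (3-oxabicyclo[3.1.0]hexan-2-one) come from intramolecular rhodium-carbene addition of diazoacetate 9 to C2=C3; the trienol comes from farnesol by allylic oxidation, chlorination and copper-catalysed SN2′ methylation (C21).
- Ring order: cyclopropane and lactone together (step 8), lactone opened (step 9), dioxane closed (step 14), cyclopropane and dioxane opened together (step 17); the cyclohexane ring is present from the start of its branch.

Key step: step 8

Atom numbers used: vinyl C1=C2, quaternary C3, E-alkene C4=C5, methine C6, C7, C8, ring C9–C14 (methylidene on C10, methyl on C13, gem-dimethyl C14), and from C3 the chain C15, C16, C17=C18 (methyl on C18), C19, C20, methine C21, isopropenyl carbon C22. Farnesol C1–C3 become C1–C3 and farnesol C4–C11 become C15–C22.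

Assumption: the antipodes of the phosphoramidite (step 4) and of the lithium amide (step 19) are taken to induce the configurations drawn; should either give the opposite sense, its mirror-image form is used and nothing else changes.

**Route**

Step 1
Reactants: 1 (2E,6E)-farnesol
Product: 2 tert-butyl(dimethyl)silyl ether of farnesol
Conditions: TBSCl, imidazole, DMF, 0 °C → rt
Reagents that add atoms: tert-butyl(chloro)dimethylsilane, CC(C)(C)[Si](C)(C)Cl
Why: Imidazole-promoted silylation of the primary allylic alcohol masks the C1 oxygen for the oxidation and Grignard steps that follow.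

Step 2
Reactants: 2 farnesyl silyl ether
Product: 3 (2E,6E,10E)-12-silyloxy-2,6,10-trimethyldodeca-2,6,10-trien-1-ol
Conditions: SeO2 (10 mol%), t-BuOOH, salicylic acid (10 mol%), CH2Cl2, 0 °C → rt, stopped at partial conversion, 2 recycled
Reagents that add atoms: tert-butyl hydroperoxide, CC(C)(C)OO (its oxygen is passed on through catalytic selenium dioxide, O=[Se]=O)
Why: The selenium dioxide allylic oxidation (Riley type, ene reaction then [2,3]-shift) should attack the E-methyl of the terminal, most electron-rich trisubstituted alkene, as is known for farnesyl ethers and esters, while the alkene next to the silyloxy group is deactivated.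

Step 3
Reactants: 3 allylic alcohol
Product: 4 (2E,6E,10E)-12-chloro silyl ether
Conditions: N-chlorosuccinimide, Me2S, CH2Cl2, −30 → 0 °C
Reagents that add atoms: N-chlorosuccinimide, O=C1CCC(=O)N1Cl
Why: Corey–Kim chlorination displaces the alkoxysulfonium ion by chloride in an SN2 step, so the primary allylic chloride should form without allylic shift and without loss of the silyl ether.

Step 4
Reactants: 4 allylic chloride
Product: 5 silyl ether of (2E,6E,10R)-3,7,10,11-tetramethyldodeca-2,6,11-trien-1-ol
Conditions: MeMgBr (Et2O, slow addition), copper thiophene-2-carboxylate Cu(O2CC4H3S) (3 mol%), (S,S,S)-phosphoramidite from 2,2'-binaphthol and bis[1-(2-methoxyphenyl)ethyl]amine (3.3 mol%), CH2Cl2, −78 °C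
Reagents that add atoms: methylmagnesium bromide, C[Mg]Br
Why: Copper-catalysed asymmetric allylic alkylation of 2-substituted E-allylic chlorides with Grignard reagents is SN2′-selective, so methyl should add to the former alkene CH (C21) while the double bond moves out to the C22 methylidene, and the phosphoramidite-bound copper chooses the alkene face that makes C21 R.

Step 5
Reactants: 5 silyl ether
Product: 6 (2E,6E,10R)-3,7,10,11-tetramethyldodeca-2,6,11-trien-1-ol (chain trienol)
Conditions: Bu4NF, THF, 0 °C → rt
Reagents that add atoms: none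
Why: Fluoride-induced desilylation frees the primary allylic alcohol and nothing else in the triene responds.

Step 6
Reactants: 6 chain trienol; 7 bromoacetyl bromide
Product: 8 trienyl bromoacetate
Conditions: NaHCO3, MeCN, 0 °C
Reagents that add atoms: none
Why: O-Acylation of the allylic alcohol by the acid bromide under bicarbonate buffering brings in C4 and C5 without acid that could ionise the allylic ester.

Step 7
Reactants: 8 trienyl bromoacetate
Product: 9 trienyl diazoacetate
Conditions: TsNHNHTs, DBU, THF, 0 °C
Reagents that add atoms: N,N'-ditosylhydrazine, Cc1ccc(cc1)S(=O)(=O)NNS(=O)(=O)c1ccc(C)cc1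
Why: N-Alkylation of the ditosylhydrazine by the bromoacetate followed by two base-induced sulfinate eliminations (Bamford–Stevens type) is an established mild route from allylic bromoacetates to diazoacetates.

Step 8
Reactants: 9 trienyl diazoacetate
Product: 10 (1S,5R,6S)-6-methyl-6-[(3E,7R)-4,7,8-trimethylnona-3,8-dien-1-yl]-3-oxabicyclo[3.1.0]hexan-2-one
Conditions: Rh2(5S-MEPY)4, dirhodium tetrakis[methyl (5S)-2-oxopyrrolidine-5-carboxylate] (1 mol%), CH2Cl2, reflux, 9 added by syringe pump over 12 h
Reagents that add atoms: none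
Why: The dirhodium carboxamidate expels N2 from 9 to give an electrophilic rhodium carbene at C4, which adds to the nearest alkene C2=C3 in one concerted, asynchronous [2+1] step that forms C3–C4 and the temporary C2–C4 bond; the closest known reaction type is the enantioselective intramolecular cyclopropanation of E-allylic diazoacetates (3-methylbut-2-enyl, geranyl and farnesyl esters) with chiral dirhodium carboxamidates. The cyclopropane closes by the carbene [2+1] addition itself and the γ-lactone is the five-membered ring of the ester tether (O, C1, C2, C4, C5), which can only be cis-fused. C3 takes its relative configuration from the E geometry of C2=C3, which is carried over so that the C3 methyl is cis to C1 and the chain C15 is exo, and its absolute configuration from the alkene face left open by the 5S ester groups of the catalyst, the same sense in which this catalyst turns 3-methylbut-2-enyl diazoacetate into the 1S,5R lactone; C2 and C4 follow from the cis fusion. The step needs face selectivity at C2=C3 and site selectivity over C17=C18, the C22 methylidene and C–H insertion: the short ester tether makes any other addition a medium or large ring, carboxamidate carbenes are mild enough to take only the allylic alkene, and slow addition keeps the carbene from dimerising. The stereocentre C21 is remote and should neither bias the addition nor be touched.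

Step 9
Reactants: 10 cyclopropane-fused lactone
Product: 11 (1S,2R,3S)-2-(hydroxymethyl)-N-methoxy-N,3-dimethyl-3-[(3E,7R)-4,7,8-trimethylnona-3,8-dien-1-yl]cyclopropane-1-carboxamide
Conditions: MeNH(OMe)·HCl, Me3Al, CH2Cl2, 0 °C → rt
Reagents that add atoms: N,O-dimethylhydroxylamine hydrochloride, CNOC.Cl
Why: Aluminium amide aminolysis (Weinreb amide formation) opens the lactone at the acyl C5–O bond, which tells the two arms of the cyclopropane apart (C1 alcohol, C5 amide) without touching a stereocentre.

Step 10
Reactants: 11 hydroxy amide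
Product: 12 tert-butyl(diphenyl)silyl ether of 11
Conditions: TBDPSCl, imidazole, DMF, 0 °C → rt
Reagents that add atoms: tert-butyl(chloro)diphenylsilane, CC(C)(C)[Si](Cl)(c1ccccc1)c1ccccc1
Why: Silylation of the primary alcohol stops relactonisation, and the diphenyl silyl ether is chosen because it should survive the later acid-catalysed acetal formation.

Step 11
Reactants: 12 silyl ether amide
Product: 13 (1S,2R,3S)-2-(silyloxymethyl)-3-methyl-3-[(3E,7R)-4,7,8-trimethylnona-3,8-dien-1-yl]cyclopropane-1-carbaldehyde
Conditions: i-Bu2AlH, THF, −78 °C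
Reagents that add atoms: none
Why: Hydride reduction of the N-methoxy-N-methylamide stops at a chelated tetrahedral intermediate that releases the C5 aldehyde only on work-up, and at −78 °C the cis-cyclopropane aldehyde should not epimerise at C4.

Step 12
Reactants: 13 cyclopropane aldehyde; 14 (4R)-4-benzyl-3-propanoyl-1,3-oxazolidin-2-one
Product: 16 syn aldol adduct (4R)-4-benzyl-3-[(2R,3S)-3-hydroxy-2-methyl-3-cyclopropylpropanoyl]oxazolidinone, via boron enolate 15 (not isolated)
Conditions: 14, n-Bu2BOTf, i-Pr2NEt, CH2Cl2, −78 → 0 °C; then 13, −78 → 0 °C; pH 7 buffer, MeOH, H2O2, 0 °C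
Reagents that add atoms: none
Why: In the Evans syn aldol the Z-boron enolate reacts through a Zimmerman–Traxler chair in which the R auxiliary, not the aldehyde, fixes both new centres, C6 (R in the adduct, S in the target numbering once C7 is reduced) and C5 (S), the C5 configuration that later lets the C5–O bond lie anti to C2–C4 with the C5 hydrogen turned towards C3.

Step 13
Reactants: 16 aldol adduct
Product: 17 (1S,2S)-1-cyclopropyl-2-methylpropane-1,3-diol (C5 and C7 hydroxyls)
Conditions: LiBH4, MeOH (1 equiv), Et2O, 0 °C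
Reagents that add atoms: none
Why: Borohydride reductive cleavage of the N-acyl oxazolidinone gives the C7 primary alcohol and returns the auxiliary without epimerising C6.

Step 14
Reactants: 17 diol
Product: 18 acetonide, (4S,5S)-2,2,5-trimethyl-1,3-dioxan-4-yl group on C4
Conditions: Me2C(OMe)2, pyridinium p-toluenesulfonate (catalytic), CH2Cl2, rt
Reagents that add atoms: 2,2-dimethoxypropane, COC(C)(C)OC
Why: Acid-catalysed transketalisation ties the 1,3-diol into a dioxane that protects C7–O and turns C5–O into the future leaving group, under conditions too mild to ionise the cyclopropylcarbinyl C5–O bond or to cleave the silyl ether.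

Step 15
Reactants: 18 acetonide silyl ether
Product: 19 cyclopropylmethanol (C1 hydroxyl free)
Conditions: Bu4NF, THF, rt
Reagents that add atoms: none
Why: Fluoride desilylation frees C1–OH while the acetonide and the alkenes stay untouched.

Step 16
Reactants: 19 cyclopropylmethanol
Product: 20 cyclopropylmethyl iodide (C1 iodide)
Conditions: PPh3, I2, imidazole, CH2Cl2, 0 °C, dark; filtered cold through basic alumina and used at once
Reagents that add atoms: iodine, II
Why: The Appel-type iodination is an SN2 displacement at primary C1 under buffered, cold, non-ionising conditions, which should keep the cyclopropylcarbinyl iodide from rearranging before it is used.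

Step 17
Reactants: 20 cyclopropylmethyl iodide
Product: 23 (2R,3E,5S,8E,12R)-5-ethenyl-2,5,9,12,13-pentamethyltetradeca-3,8,13-trien-1-ol, via alkyllithium 21 (not isolated), via hemiketal alkoxide 22 (not isolated)
Conditions: t-BuLi (2.2 equiv), pentane/Et2O 3:2, −78 → −20 °C; aqueous NH4Cl
Reagents that add atoms: none
Why: Proposed new method: iodine–lithium exchange under conditions in which primary iodides exchange without free radicals gives the C1 alkyllithium 21, and because cyclopropylmethyllithiums open to homoallyllithiums and the C2–C4 bond here is anti-periplanar to the C5–O bond of the dioxane, the electrons of C1–Li should flow into C1=C2 and those of C2–C4 into C4=C5 while the acetal oxygen leaves as alkoxide 22 (a 1,4-elimination relayed through the three-membered ring) with all four bonds of C3 intact, the E geometry following from the rotamer in which the C5 hydrogen and not C6 lies over the ring towards the cis methyl of C3, and cleavage of C2–C3 being disfavoured because it would leave a tertiary carbanion with no leaving group; the closest known reaction types are the ring opening of cyclopropylmethyllithium to but-3-enyllithium and the β-alkoxide (Boord-type) elimination of organolithiums from iodo acetonides.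

Step 18
Reactants: 23 trienol
Product: 24 4-methylbenzenesulfonate of 23
Conditions: TsCl, Et3N, 4-(dimethylamino)pyridine (catalytic), CH2Cl2, 0 °C
Reagents that add atoms: 4-methylbenzenesulfonyl chloride, Cc1ccc(cc1)S(=O)(=O)Cl
Why: Sulfonylation of the primary C7 alcohol gives the electrophile for the final coupling without touching C6.

Step 19
Reactants: 25 4-methylcyclohexanone
Product: 26 trimethyl{[(4S)-4-methylcyclohex-1-en-1-yl]oxy}silane
Conditions: (R,R)-bis(1-phenylethyl)amine, n-BuLi, Me3SiCl present from the start, THF, −100 °C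
Reagents that add atoms: chlorotrimethylsilane, C[Si](C)(C)Cl
Why: Enantioselective deprotonation of a prochiral 4-substituted cyclohexanone by a chiral lithium amide with in situ silyl trapping removes one of the two enantiotopic α-hydrogens, which makes the methyl-bearing carbon (C13) a stereocentre of S configuration.

Step 20
Reactants: 26 silyl enol ether
Product: 27 (4S)-4-methylcyclohex-2-en-1-one
Conditions: Pd(OAc)2 (10 mol%), O2 (1 atm), DMSO, rt
Reagents that add atoms: none
Why: Saegusa–Ito oxidation (palladium enolate, then β-hydride elimination) places the enone double bond on the side of the enol ether and leaves C13 alone.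

Step 21
Reactants: 27 enone
Product: 28 {[(3R,4S)-3,4-dimethylcyclohex-1-en-1-yl]oxy}trimethylsilane
Conditions: Me2CuLi (from MeLi and CuBr·SMe2), Me3SiCl, THF, −78 °C; Et3N quench
Reagents that add atoms: lithium dimethylcuprate, [Li+].C[Cu-]C; chlorotrimethylsilane, C[Si](C)(C)Cl
Why: Silyl-accelerated cuprate conjugate addition puts the first methyl on C14 (trans to the C13 methyl, a centre that is erased next) and traps the enolate regiospecifically as the silyl enol ether.

Step 22
Reactants: 28 silyl enol ether
Product: 29 (4S)-3,4-dimethylcyclohex-2-en-1-one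
Conditions: Pd(OAc)2 (10 mol%), O2 (1 atm), DMSO, rt
Reagents that add atoms: none
Why: A second Saegusa–Ito oxidation restores the enone, now with the β-methyl in place, and C13 is again untouched.

Step 23
Reactants: 29 β-methyl enone
Product: 31 (2S,4S)-2-(hydroxymethyl)-3,3,4-trimethylcyclohexan-1-one, via enolate 30 (not isolated)
Conditions: Me2CuLi (from MeLi and CuBr·SMe2), Et2O, −20 → 0 °C; CH2O gas (from cracked paraformaldehyde), −78 °C; aqueous NH4Cl, −78 °C
Reagents that add atoms: lithium dimethylcuprate, [Li+].C[Cu-]C; formaldehyde, C=O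
Why: The second cuprate conjugate addition makes the gem-dimethyl carbon C14 and gives the C10–C9 enolate regiospecifically, and its aldol trapping by formaldehyde should follow the axial path anti to the pseudoaxial C14 methyl in a chair-like transition state with the C13 methyl equatorial, which sets C9 with the new CH2OH (C8) trans to the C13 methyl under kinetic control.

Step 24
Reactants: 31 hydroxymethyl ketone
Product: 32 tert-butyl(dimethyl)silyl ether of 31
Conditions: TBSCl, imidazole, DMF, 0 °C
Reagents that add atoms: tert-butyl(chloro)dimethylsilane, CC(C)(C)[Si](C)(C)Cl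
Why: Silylation of the β-hydroxy ketone blocks retro-aldol cleavage and dehydration before the carbonyl is methylenated.

Step 25
Reactants: 32 silyloxy ketone
Product: 33 tert-butyl(dimethyl){[(1S,3S)-2,2,3-trimethyl-6-methylidenecyclohexyl]methoxy}silane
Conditions: Zn, CH2Br2, TiCl4, THF (reagent preformed at 5 °C); then 32, CH2Cl2, rt
Reagents that add atoms: dibromomethane, BrCBr
Why: Takai–Lombardo methylenation is not basic, so the C10 carbonyl should become the methylidene without enolisation at C9 or β-elimination of the silyloxy group, after which C9 can no longer epimerise.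

Step 26
Reactants: 33 silyl ether
Product: 34 [(1S,3S)-2,2,3-trimethyl-6-methylidenecyclohexyl]methanol
Conditions: Bu4NF, THF, rt
Reagents that add atoms: none
Why: Fluoride desilylation frees the C8 alcohol and leaves the exocyclic alkene in place.

Step 27
Reactants: 34 ring alcohol
Product: 35 (1S,3S)-1-(bromomethyl)-2,2,3-trimethyl-6-methylidenecyclohexane
Conditions: CBr4, PPh3, CH2Cl2, 0 °C
Reagents that add atoms: carbon tetrabromide, BrC(Br)(Br)Br
Why: The Appel bromination is a neutral SN2 displacement at primary C8, so the exocyclic alkene should not migrate and C9 is not affected.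

Step 28
Reactants: 35 ring bromide; 24 chain tosylate
Product: 37 target hydrocarbon, via Grignard reagent 36 (not isolated)
Conditions: 35, Mg, THF, rt; then 24, Li2CuCl4 (5 mol%), THF, −20 °C → rt
Reagents that add atoms: none
Why: Copper-catalysed coupling of a primary alkyl Grignard reagent with a primary tosylate (Kochi–Schlosser type) forms C7–C8 by displacement at C7, and neither reacting carbon nor the neighbouring centres C6 and C9 can be epimerised under these conditions.

**Compound list**
1 | (2E,6E)-farnesol | CC(C)=CCC/C(C)=C/CC/C(C)=C/CO | starting material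
2 | tert-butyl(dimethyl){[(2E,6E)-3,7,11-trimethyldodeca-2,6,10-trien-1-yl]oxy}silane | CC(C)=CCC/C(C)=C/CC/C(C)=C/CO[Si](C)(C)C(C)(C)C | intermediate
3 | (2E,6E,10E)-12-{[tert-butyl(dimethyl)silyl]oxy}-2,6,10-trimethyldodeca-2,6,10-trien-1-ol | OC/C(C)=C/CC/C(C)=C/CC/C(C)=C/CO[Si](C)(C)C(C)(C)C | intermediate
4 | tert-butyl{[(2E,6E,10E)-12-chloro-3,7,11-trimethyldodeca-2,6,10-trien-1-yl]oxy}dimethylsilane | ClC/C(C)=C/CC/C(C)=C/CC/C(C)=C/CO[Si](C)(C)C(C)(C)C | intermediate
5 | tert-butyl(dimethyl){[(2E,6E,10R)-3,7,10,11-tetramethyldodeca-2,6,11-trien-1-yl]oxy}silane | CC(C)(C)[Si](C)(C)OC/C=C(\C)CC/C=C(\C)CC[C@@H](C)C(=C)C | intermediate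
6 | (2E,6E,10R)-3,7,10,11-tetramethyldodeca-2,6,11-trien-1-ol | OC/C=C(\C)CC/C=C(\C)CC[C@@H](C)C(=C)C | intermediate
7 | bromoacetyl bromide | BrCC(Br)=O | starting material
8 | (2E,6E,10R)-3,7,10,11-tetramethyldodeca-2,6,11-trien-1-yl bromoacetate | BrCC(=O)OC/C=C(\C)CC/C=C(\C)CC[C@@H](C)C(=C)C | intermediate
9 | (2E,6E,10R)-3,7,10,11-tetramethyldodeca-2,6,11-trien-1-yl diazoacetate | [N-]=[N+]=CC(=O)OC/C=C(\C)CC/C=C(\C)CC[C@@H](C)C(=C)C | intermediate
10 | (1S,5R,6S)-6-methyl-6-[(3E,7R)-4,7,8-trimethylnona-3,8-dien-1-yl]-3-oxabicyclo[3.1.0]hexan-2-one (C3 methyl on the lactone face, chain exo) | O1C[C@H]2[C@@](C)([C@H]2C1=O)CC/C=C(\C)CC[C@@H](C)C(=C)C | intermediate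
11 | (1S,2R,3S)-2-(hydroxymethyl)-N-methoxy-N,3-dimethyl-3-[(3E,7R)-4,7,8-trimethylnona-3,8-dien-1-yl]cyclopropane-1-carboxamide (amide, CH2OH and ring methyl all cis) | OC[C@H]1[C@@](C)([C@H]1C(=O)N(C)OC)CC/C=C(\C)CC[C@@H](C)C(=C)C | intermediate
12 | tert-butyl(diphenyl)silyl ether of 11 | CC(C)(C)[Si](c1ccccc1)(c1ccccc1)OC[C@H]1[C@@](C)([C@H]1C(=O)N(C)OC)CC/C=C(\C)CC[C@@H](C)C(=C)C | intermediate
13 | (1S,2R,3S)-2-({[tert-butyl(diphenyl)silyl]oxy}methyl)-3-methyl-3-[(3E,7R)-4,7,8-trimethylnona-3,8-dien-1-yl]cyclopropane-1-carbaldehyde | CC(C)(C)[Si](c1ccccc1)(c1ccccc1)OC[C@H]1[C@@](C)([C@H]1C=O)CC/C=C(\C)CC[C@@H](C)C(=C)C | intermediate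
14 | (4R)-4-benzyl-3-propanoyl-1,3-oxazolidin-2-one | CCC(=O)N1[C@H](Cc2ccccc2)COC1=O | starting material
15 | Z-dibutylboron enolate of 14 | C/C=C(\OB(CCCC)CCCC)N1[C@H](Cc2ccccc2)COC1=O | intermediate
16 | (4R)-4-benzyl-3-[(2R,3S)-3-hydroxy-2-methyl-3-(cyclopropyl residue of 13)propanoyl]-1,3-oxazolidin-2-one (syn aldol; C5 S, C6 R) | CC(C)(C)[Si](c1ccccc1)(c1ccccc1)OC[C@H]1[C@@](C)([C@H]1[C@H](O)[C@@H](C)C(=O)N1[C@H](Cc2ccccc2)COC1=O)CC/C=C(\C)CC[C@@H](C)C(=C)C | intermediate
17 | (1S,2S)-2-methyl-1-(cyclopropyl residue of 13)propane-1,3-diol | CC(C)(C)[Si](c1ccccc1)(c1ccccc1)OC[C@H]1[C@@](C)([C@H]1[C@H](O)[C@@H](C)CO)CC/C=C(\C)CC[C@@H](C)C(=C)C | intermediate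
18 | acetonide of 17: (4S,5S)-2,2,5-trimethyl-1,3-dioxan-4-yl group on C4, C1 silyl ether | CC(C)(C)[Si](c1ccccc1)(c1ccccc1)OC[C@H]1[C@@](C)([C@H]1[C@@H]2OC(C)(C)OC[C@@H]2C)CC/C=C(\C)CC[C@@H](C)C(=C)C | intermediate
19 | cyclopropylmethanol from 18 (C1 hydroxyl, all-cis cyclopropane as in 10) | OC[C@H]1[C@@](C)([C@H]1[C@@H]2OC(C)(C)OC[C@@H]2C)CC/C=C(\C)CC[C@@H](C)C(=C)C | intermediate
20 | cyclopropylmethyl iodide from 19 (C1 iodide) | IC[C@H]1[C@@](C)([C@H]1[C@@H]2OC(C)(C)OC[C@@H]2C)CC/C=C(\C)CC[C@@H](C)C(=C)C | intermediate
21 | C1 cyclopropylmethyllithium from 20 | [Li]C[C@H]1[C@@](C)([C@H]1[C@@H]2OC(C)(C)OC[C@@H]2C)CC/C=C(\C)CC[C@@H](C)C(=C)C | intermediate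
22 | lithium alkoxide of the acetone hemiketal of 23 | C=C[C@@](C)(/C=C/[C@@H](C)COC(C)(C)O[Li])CC/C=C(\C)CC[C@@H](C)C(=C)C | intermediate
23 | (2R,3E,5S,8E,12R)-5-ethenyl-2,5,9,12,13-pentamethyltetradeca-3,8,13-trien-1-ol | C=C[C@@](C)(/C=C/[C@@H](C)CO)CC/C=C(\C)CC[C@@H](C)C(=C)C | intermediate
24 | (2R,3E,5S,8E,12R)-5-ethenyl-2,5,9,12,13-pentamethyltetradeca-3,8,13-trien-1-yl 4-methylbenzenesulfonate | C=C[C@@](C)(/C=C/[C@@H](C)COS(=O)(=O)c1ccc(C)cc1)CC/C=C(\C)CC[C@@H](C)C(=C)C | intermediate
25 | 4-methylcyclohexanone | CC1CCC(=O)CC1 | starting material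
26 | trimethyl{[(4S)-4-methylcyclohex-1-en-1-yl]oxy}silane | C[C@H]1CCC(O[Si](C)(C)C)=CC1 | intermediate
27 | (4S)-4-methylcyclohex-2-en-1-one | C[C@H]1CCC(=O)C=C1 | intermediate
28 | {[(3R,4S)-3,4-dimethylcyclohex-1-en-1-yl]oxy}trimethylsilane (methyls trans) | C[C@H]1CCC(O[Si](C)(C)C)=C[C@@H]1C | intermediate
29 | (4S)-3,4-dimethylcyclohex-2-en-1-one | C[C@H]1CCC(=O)C=C1C | intermediate
30 | lithium (4S)-3,3,4-trimethylcyclohex-1-en-1-olate | C[C@H]1CCC(O[Li])=CC1(C)C | intermediate
31 | (2S,4S)-2-(hydroxymethyl)-3,3,4-trimethylcyclohexan-1-one (CH2OH trans to the 4-methyl) | OC[C@H]1C(=O)CC[C@H](C)C1(C)C | intermediate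
32 | (2S,4S)-2-({[tert-butyl(dimethyl)silyl]oxy}methyl)-3,3,4-trimethylcyclohexan-1-one | CC(C)(C)[Si](C)(C)OC[C@H]1C(=O)CC[C@H](C)C1(C)C | intermediate
33 | tert-butyl(dimethyl){[(1S,3S)-2,2,3-trimethyl-6-methylidenecyclohexyl]methoxy}silane | CC(C)(C)[Si](C)(C)OC[C@H]1C(=C)CC[C@H](C)C1(C)C | intermediate
34 | [(1S,3S)-2,2,3-trimethyl-6-methylidenecyclohexyl]methanol | OC[C@H]1C(=C)CC[C@H](C)C1(C)C | intermediate
35 | (1S,3S)-1-(bromomethyl)-2,2,3-trimethyl-6-methylidenecyclohexane | BrC[C@H]1C(=C)CC[C@H](C)C1(C)C | intermediate
36 | {[(1S,3S)-2,2,3-trimethyl-6-methylidenecyclohexyl]methyl}magnesium bromide | Br[Mg]C[C@H]1C(=C)CC[C@H](C)C1(C)C | intermediate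
37 | (1S,3S)-1-[(3S,4E,6S,9E,13R)-6-ethenyl-3,6,10,13,14-pentamethylpentadeca-4,9,14-trien-1-yl]-2,2,3-trimethyl-6-methylidenecyclohexane (CNP0293684.2) | C=C[C@@](C)(/C=C/[C@@H](C)CC[C@H]1C(=C)CC[C@H](C)C1(C)C)CC/C=C(\C)CC[C@@H](C)C(=C)C | target

**Step count**
Total: 28 steps. Longest linear sequence: 19 steps (steps 1–18 and 28, from farnesol); the ring branch is steps 19–27.

**Steps most likely to fail**

1. Step 17 (fragmentation). The exchange may leak into single-electron paths, in which a cyclopropylmethyl radical opens towards C3 and cuts C2–C3. The iodide may ionise and rearrange before exchange. The elimination may run stepwise and lose the E geometry. Fallback (known chemistry), setting out from trienol 6 and returning at alcohol 23: 6 is phosphorylated with ClP(O)(OEt)2 and pyridine to the allylic diethyl phosphate F1. Separately, commercial methyl (S)-3-hydroxy-2-methylpropanoate, COC(=O)[C@@H](C)CO, is silylated to the silyloxy ester F2, reduced with i-Bu2AlH at −78 °C to the aldehyde F3 and homologated with the Ohira–Bestmann reagent to the alkyne F4. Cis-hydroalumination of F4 with i-Bu2AlH in hexane gives the E-alkenylalane F5. Copper-catalysed enantioselective SN2′ substitution of F1 by F5 (CuCl2·2H2O, chiral sulfonate-bearing imidazolinium salt as N-heterocyclic carbene precursor, THF, −15 °C), a known way to quaternary centres with a vinyl and an E-alkenyl group from E-trisubstituted allylic phosphates, forms C3–C4 and sets C3 while the allylic shift makes C1=C2, giving the silyl ether F6. Bu4NF then gives 23.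

2. Step 8 (carbene addition). Face selectivity may be eroded, and C21 is too remote for the cyclopropane epimers to be separable; carbene dimerisation may also compete with the addition. Fallback, setting out from lactone 10 as obtained (any isomer ratio; an achiral dirhodium carboxamidate such as Rh2(NHCOCH3)4 then serves as well) and returning at aldehyde 13: LiAlH4 reduces 10 to the diol F7, in which the two CH2OH arms differ only through the remote C21, so both cyclopropane epimers converge on one compound. Lipase-catalysed acetylation (Burkholderia cepacia or porcine pancreatic lipase, chosen by screening for the C5 arm, vinyl acetate), a known desymmetrisation of cis-1,2-bis(hydroxymethyl)cyclopropanes, gives the monoacetate F8. TBDPSCl and imidazole give the silyl ether acetate F9, K2CO3 in MeOH the alcohol F10, and Dess–Martin periodinane 13.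

3. Step 28 (C7–C8 coupling). Displacement at the β-branched tosylate by the hindered Grignard reagent may be slow, so that elimination towards the conjugated diene or homocoupling takes over. Fallback, setting out from ring alcohol 34 and tosylate 24 and returning at 37: 34 with PhSSPh and Bu3P gives the sulfide F11, and H2O2 with (NH4)6Mo7O24 the sulfone F12. Tosylate 24 with NaI in acetone gives the iodide F13. The α-sulfonyl carbanion of F12 (n-BuLi, THF/HMPA, −78 °C) is alkylated by F13 to the coupled sulfone F14 (both C8 epimers), and reductive desulfonylation with sodium amalgam Na(Hg), Na2HPO4, MeOH gives 37 (Julia-type sulfone alkylation and desulfonylation).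

**Further compounds**
F1 | step 17 | diethyl (2E,6E,10R)-3,7,10,11-tetramethyldodeca-2,6,11-trien-1-yl phosphate | CCOP(=O)(OCC)OC/C=C(\C)CC/C=C(\C)CC[C@@H](C)C(=C)C
F2 | step 17 | methyl (2S)-3-{[tert-butyl(dimethyl)silyl]oxy}-2-methylpropanoate | COC(=O)[C@@H](C)CO[Si](C)(C)C(C)(C)C
F3 | step 17 | (2S)-3-{[tert-butyl(dimethyl)silyl]oxy}-2-methylpropanal | O=C[C@@H](C)CO[Si](C)(C)C(C)(C)C
F4 | step 17 | tert-butyl(dimethyl){[(2R)-2-methylbut-3-yn-1-yl]oxy}silane | C#C[C@@H](C)CO[Si](C)(C)C(C)(C)C
F5 | step 17 | [(1E,3R)-4-{[tert-butyl(dimethyl)silyl]oxy}-3-methylbut-1-en-1-yl]bis(2-methylpropyl)alane | CC(C)C[Al](CC(C)C)/C=C/[C@@H](C)CO[Si](C)(C)C(C)(C)C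
F6 | step 17 | tert-butyl(dimethyl)silyl ether of 23 | C=C[C@@](C)(/C=C/[C@@H](C)CO[Si](C)(C)C(C)(C)C)CC/C=C(\C)CC[C@@H](C)C(=C)C
F7 | step 8 | all-cis [3-methyl-3-((3E,7R)-4,7,8-trimethylnona-3,8-dien-1-yl)cyclopropane-1,2-diyl]dimethanol | OC[C@H]1[C@@](C)([C@H]1CO)CC/C=C(\C)CC[C@@H](C)C(=C)C
F8 | step 8 | monoacetate of F7 on the C5 oxygen | OC[C@H]1[C@@](C)([C@H]1COC(C)=O)CC/C=C(\C)CC[C@@H](C)C(=C)C
F9 | step 8 | tert-butyl(diphenyl)silyl ether of F8 | CC(C)(C)[Si](c1ccccc1)(c1ccccc1)OC[C@H]1[C@@](C)([C@H]1COC(C)=O)CC/C=C(\C)CC[C@@H](C)C(=C)C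
F10 | step 8 | C5 alcohol carrying the C1 silyl ether | CC(C)(C)[Si](c1ccccc1)(c1ccccc1)OC[C@H]1[C@@](C)([C@H]1CO)CC/C=C(\C)CC[C@@H](C)C(=C)C
F11 | step 28 | {[(1S,3S)-2,2,3-trimethyl-6-methylidenecyclohexyl]methyl}(phenyl)sulfane | c1ccccc1SC[C@H]1C(=C)CC[C@H](C)C1(C)C
F12 | step 28 | {[(1S,3S)-2,2,3-trimethyl-6-methylidenecyclohexyl]methyl}sulfonylbenzene | O=S(=O)(c1ccccc1)C[C@H]1C(=C)CC[C@H](C)C1(C)C
F13 | step 28 | iodide corresponding to tosylate 24 | C=C[C@@](C)(/C=C/[C@@H](C)CI)CC/C=C(\C)CC[C@@H](C)C(=C)C
F14 | step 28 | C8-phenylsulfonyl derivative of 37 (C8 epimers) | C=C[C@@](C)(/C=C/[C@@H](C)CC([C@H]1C(=C)CC[C@H](C)C1(C)C)S(=O)(=O)c1ccccc1)CC/C=C(\C)CC[C@@H](C)C(=C)C
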